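The question was which one change to make to the next flask, and how much Z that flask holds at 30 min, and both hung on what stops Z there.

| flask | X | Q | remark | time |
|---|---|---|---|---|
| noon | 1 M | 0.70 equiv | run made earlier |  |
| dawn | 2 M | 1 equiv | run made earlier |  |
| flask | 2.0 M | 0.700 equiv |  | 30 min |

| run | time / min | Z / % |
|---|---|---|
| noon | 2.00 | 19.5 |
| noon | 4.00 | 32.8 |
| noon | 10.0 | 53.4 |
| noon | 25.0 | 64.1 |
| dawn | 6.00 | 63.6 |
| dawn | 12.0 | 76.2 |
| dawn | 20.0 | 83.2 |
| dawn | 25.0 | 82.6 |

(standard deviation of a reading: 1 percentage point)

- percent here means X units held: one G or L counts as two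
- X is a solid; its amount is given per volume of the solution
- on the list of suspects stand: X <-> E; E + Q -> Z; 2 E -> G; 2 X -> L
- at the start none of X is in solution

- amount of Z at 30 min, in percent of the X charged
- the change that raises the amount of Z at 30 min, in percent of the X charged most ("none" if none brings more than 2 percentage points) (Wednesday's / Thursday's / Friday's / none)
- amount of Z at 30 min, in percent of the X charged, after Friday's

- Wednesday's: doubling the dissolution coefficient of X, all else as stated
- Thursday's: doubling the amount of Q, all else as stated
- Friday's: doubling the solubility of X, all else as stated

Each Z on the list of suspects takes one Q, so I reckoned with the Q ceiling, the equivalents of Q charged read as a percentage of the X charged, here 70.0%. Dawn, with a ceiling of 100%, read 83.2% at 20.0 min and 82.6% at 25.0 min, a step of 0.6 percentage points against a scatter of 1 point, so I read no plateau from that pair. The flask has dawn's charge of X, but its ceiling is lower than both readings, so I took Q as its limiting reagent.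

Noon, with the same equivalents, had come within 5.9 points of the ceiling at 25.0 min and was still rising. The flask is twice as concentrated and runs longer, so I committed to Z between 64.1% and 70.0%.

Wednesday's and Friday's leave Q as charged, so I allowed each at most that gap. Thursday's charges 1.40 of Q, more than dawn's 1 equiv, and dawn's reading at 20.0 min stood 13 points above the present ceiling, which is more than the gap. I chose Thursday's.

The forecast gave 65%, Thursday's and 61% after Friday's, a last figure below my range, with the words “Doubling Q removes the cap”.

The flask gave 68.2%, which is 1.8 points under its ceiling, with 2.54% of its Q left. The best change was Thursday's, worth 19 points, against 0.66 points for Wednesday's and 0.83 points for Friday's, which reached 69.1%.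

    X ⇌ E, rate k1*(cs1 - [E]) while solid is left; crystals form when [E] > cs1 (solubility = 1.50 M, k = 0.0160 /s)
    E + Q → Z (k = 0.00410 /M/s)
    2 E → G (k = 8.50 × 10⁻⁵ /M/s)
    2 X → L (k = 9.40 × 10⁻⁴ /M/s)

The neighbouring flask differs by holding 0.420 equiv of Q, so its ceiling is 42.0%. At 30.0 min it held 41.9% of Z, with 0.21% of its Q left and 11.1% of G, while 34% of the charged X was still there, solid or dissolved.

The runs were computed with made-up constants; noise was put on by code.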